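The rate constants come from no measurement; the rest is arithmetic.

We leave this flask closed for the whole run and read it once, at the end.

substrate 20 mM; reagent 80.0 mM; free catalyst 0.50 mM; time 80 min

    catalyst intermediate D → free catalyst + target (k1 = 66 s⁻¹)
    catalyst intermediate A → by-product + catalyst intermediate B (k2 = 0.49 s⁻¹)
    substrate + catalyst intermediate C ⇌ catalyst intermediate D (K3 = 63 M⁻¹, k3 = 1500 M⁻¹ s⁻¹)
    catalyst intermediate B ⇌ catalyst intermediate C (K4 = 0.21, k4 = 1.3 s⁻¹)
    reagent + free catalyst ⇌ catalyst intermediate A (K5 = 5.6 M⁻¹, k5 = 12 M⁻¹ s⁻¹)
    target ⇌ isomer of the product (K6 = 1.9, k6 = 0.0075 s⁻¹)

- which holds at 80 min: what has brought the reaction to rest, or that it has not come to rest (it is still moving / all of the substrate has reacted / no working catalyst is left / the reagent has run out first / forward and back rates have come level)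
- share of the substrate used up at 80 min
- target at 80 min, in percent of the substrate charged
- isomer of the product at 80 min, in percent of the substrate charged

For whoever takes over the bench: the flask starts with substrate, reagent and free catalyst. Substrate is the limiting reagent, 20 mM against 80.0 mM of reagent. By our reckoning one turn of the catalyst takes τ = 8.41 s. That covers binding reagent, falling back, shedding by-product and passing from intermediate B to C, with reagent held at its charge and the substrate steps taken as quick. So 0.50 mM of catalyst works through the charge in about 5.60 min, well inside the 80 min.

Target meanwhile turns into its isomer and back, relaxing at λ = 0.687 min⁻¹, both directions together, towards a balance of 34.5% target (thermodynamic control). Divide the filling rate, one over that filling time, by λ, and time drops out. Multiplied by the isomer's balance share, this gives the overhang h = 17.0%, the part of the charge by which target stands above its balance while the cycle feeds it.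

So do not quench when the substrate has reacted, since a sample then shows overhang, not balance. Left to the end, λ times the run is 55.0, so we expect complete conversion with target at its balance.

The forecast agrees: all of the substrate has reacted, conversion 100%, target 34.5%, isomer 65.5%, on the ground that “the irreversible product-release step leaves nothing to push it back”.

The run gives all of the substrate has reacted, conversion 100%, target 34.5%, isomer 65.5%.

In this flask the relaxation half-life of 1.01 min is short against the 80 min, and target stands at 40.0% at 8.00 min, above the balance of 34.5%, on the side of the overhang h = 17.0%, whereas at 40.0 min it stands at 34.5%. In the flask with 140 mM of reagent the same reckoning shortens τ to 6.01 s and raises the overhang to 23.8%, and that flask holds 34.5% target at 80.0 min.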